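A direct plan would make the γ-keto acid A1 from an aryl Grignard reagent and a cyclic anhydride and condense it with the matching benzaldehyde to the arylidene butenolide A2.
It would open and cyclodehydrate A2 in methanolic acid to the methyl 4-aryl-2-naphthoate A3 (C4–C4a closure) and saponify A3 to the acid A4.
It would then couple A4 with O-benzylated (R)-danshensu to the heptabenzyl ester A5 and hydrogenolyse.
The mono-acylation of the Grignard reagent would be weak: the keto-carboxylate can take up a second aryl group, and lactone and biaryl by-products would cut throughput at the very start.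
The butenolide opening/cyclodehydration would be weak: a para-alkoxy-deactivated aryl ketone would have to be attacked from only one alkene geometry, in hot mineral acid, next to four benzyl ethers.
The ester shuffle would add three operations and no complexity: a methyl ester is made, saponified, and a bulky naphthoic acid is then coupled late with a hindered, epimerisable α-hydroxy ester.

C4 of the naphthalene carries two identical catechol rings: fused ring A (through C4a) and pendant ring C. Cutting C2–C3 and C1–C8a therefore unravels ring B into a symmetrical 1,1-diarylethene (C4=C3) and a C1–C2–CO2 unit, the formylacetate of (R)-danshensu. In the key step an electrophilic C2 radical adds to the alkene CH2, the C4 cation is parked as a dihydrofuran, and acid lets C1 close on either aryl ring, a degenerate choice. Ring B, its 2,4-pattern and the chiral ester arrive together, so there is no organometallic mono-acylation, no geometry-dependent ketone cyclodehydration, no ester exchange and no late coupling of a naphthoic acid.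

Key step: step 5

Assumption: sodium (R)-danshensu is taken as a commercial chiral-pool compound; the labels C1–C8a follow the naphthalene-2-carboxylate numbering of the target (ester on C2, ring C on C4, hydroxyls on C6/C7).

## Route

Step 1
Reactants: 1 4-bromobenzene-1,2-diol (4-bromocatechol)
Product: 2 5-bromo-2,2-diphenyl-1,3-benzodioxole
Conditions: Ph2CCl2 (1.1 equiv), neat, 160 °C, N2 sweep
Reagents that add atoms: dichlorodiphenylmethane, ClC(Cl)(c1ccccc1)c1ccccc1
Why: Ketalisation of a catechol with a gem-dichloride, driven by loss of HCl gas, should give a diphenylmethylene ketal that has no O–CH2 hydrogens, tolerates organolithium and Mn(III) reagents, and falls by hydrogenolysis at the end.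

Step 2
Reactants: 2 5-bromo-2,2-diphenyl-1,3-benzodioxole (2.1 equiv); 3 ethyl acetate
Product: 6 1,1-bis(2,2-diphenyl-1,3-benzodioxol-5-yl)ethene, via (2,2-diphenyl-1,3-benzodioxol-5-yl)lithium 4 (not isolated), via 1,1-bis(2,2-diphenyl-1,3-benzodioxol-5-yl)ethan-1-ol 5 (not isolated)
Conditions: n-BuLi, THF, −78 °C; 3 (1.0 equiv), −78 °C → rt; H2O; then PPTS (5 mol%), toluene, 80 °C
Reagents that add atoms: none
Why: Bromine–lithium exchange, exhaustive double addition of the aryllithium to the ester (both additions are wanted, so no chemoselectivity is at stake) and E1 dehydration of the tertiary carbinol, stabilised by two para oxygens, should give the symmetrical alkene that holds C4 and C3.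

Step 3
Reactants: 7 sodium (2R)-3-(3,4-dihydroxyphenyl)-2-hydroxypropanoate (sodium danshensu)
Product: 8 benzyl (2R)-3-[3,4-bis(benzyloxy)phenyl]-2-hydroxypropanoate
Conditions: BnBr (3.3 equiv), K2CO3 (2.5 equiv), DMF, rt, N2
Reagents that add atoms: benzyl bromide, BrCc1ccccc1
Why: Williamson and carboxylate O-alkylation in which carbonate ionises only the two phenols beside the carboxylate, so the secondary alcohol stays free and the (R) centre is not touched.

Step 4
Reactants: 8 benzyl (2R)-3-[3,4-bis(benzyloxy)phenyl]-2-hydroxypropanoate; 9 propiolic acid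
Product: 11 benzyl (2R)-3-[3,4-bis(benzyloxy)phenyl]-2-{[(2E)-3-(morpholin-4-yl)prop-2-enoyl]oxy}propanoate, via benzyl (2R)-3-[3,4-bis(benzyloxy)phenyl]-2-(prop-2-ynoyloxy)propanoate 10 (not isolated)
Conditions: DCC, DMAP (2 mol%), CH2Cl2, −20 → 0 °C; filter; then morpholine (1.0 equiv), 0 °C
Reagents that add atoms: morpholine, C1COCCN1
Why: Steglich esterification acylates the O–H without breaking the C–O bond at the stereocentre, and aza-Michael addition of morpholine to the alkynoate should give the (E)-enaminoester, a storable mask of the self-condensing formylacetate.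

Step 5
Reactants: 11 benzyl (2R)-3-[3,4-bis(benzyloxy)phenyl]-2-{[(2E)-3-(morpholin-4-yl)prop-2-enoyl]oxy}propanoate (1.3 equiv); 6 1,1-bis(2,2-diphenyl-1,3-benzodioxol-5-yl)ethene
Product: 14 (2R)-1-(benzyloxy)-3-[3,4-bis(benzyloxy)phenyl]-1-oxopropan-2-yl 8-(2,2-diphenyl-1,3-benzodioxol-5-yl)-2,2-diphenylnaphtho[2,3-d][1,3]dioxole-6-carboxylate, via benzyl (2R)-3-[3,4-bis(benzyloxy)phenyl]-2-[(3-oxopropanoyl)oxy]propanoate 12 (not isolated), via (2R)-1-(benzyloxy)-3-[3,4-bis(benzyloxy)phenyl]-1-oxopropan-2-yl 5,5-bis(2,2-diphenyl-1,3-benzodioxol-5-yl)-4,5-dihydrofuran-3-carboxylate 13 (not isolated)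
Conditions: Mn(OAc)3·2H2O (2.5 equiv), AcOH–CH2Cl2 (4:1), 40 °C, N2; aq. NaHCO3 work-up; then CSA (20 mol%), 4 Å MS, toluene, 60 °C
Reagents that add atoms: none
Why: In wet AcOH the vinylogous carbamate 11 is unmasked to the enolised formylacetate 12, whose Mn(III) enolate gives an electrophilic C2 radical that adds only to the free CH2 terminus of the nucleophilic alkene 6 (C2–C3 bond); the bis(alkoxyaryl)methyl radical so formed is oxidised at once by the second Mn(III) to the C4 cation, which the enol oxygen captures as the five-membered ring of 13. This is the Mn(OAc)3-mediated oxidative [3+2] addition of 1,3-dicarbonyl compounds to 1,1-diarylethenes, followed by a Bradsher-type aromatic cyclodehydration. Under CSA the C–O bond of 13 should ionise again, because the leaving group is a vinylogous carboxylate and the cation is stabilised by two para oxygens; loss of a C3 proton gives the 2-(2,2-diarylvinyl)formylacetate, the protonated aldehyde carbon C1 is attacked by the aryl ring cis to it (6-exo-trig Friedel–Crafts closure, C1–C8a bond), and loss of water aromatises ring B. The step needs cross- over self-coupling, secured by the polarity match of an electrophilic radical with an electron-rich, non-polymerisable alkene; it needs closure at the ring carbon para to a dioxole oxygen and not at the hindered carbon between two substituents, secured by electronics and sterics together; and it needs no control of alkene geometry, because the two aryl groups on C4 are identical and either one gives 14. No new stereocentre survives (C2 becomes sp2), and the (R) centre lies in the alkoxy part of the ester and meets only weak acid, so it should not be scrambled. N2 is required because O2 would trap the diarylmethyl radical, and the temperature is held at 40 °C so that solvent-derived carboxymethyl radicals stay negligible.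

Step 6
Reactants: 14 (2R)-1-(benzyloxy)-3-[3,4-bis(benzyloxy)phenyl]-1-oxopropan-2-yl 8-(2,2-diphenyl-1,3-benzodioxol-5-yl)-2,2-diphenylnaphtho[2,3-d][1,3]dioxole-6-carboxylate
Product: 15 eritrichin, (2R)-3-(3,4-dihydroxyphenyl)-2-{[4-(3,4-dihydroxyphenyl)-6,7-dihydroxynaphthalene-2-carbonyl]oxy}propanoic acid
Conditions: H2 (3 bar), Pd(OH)2/C, THF–MeOH (1:1), rt; filter under Ar
Reagents that add atoms: none
Why: Catalytic hydrogenolysis should cleave every benzylic C–O bond (two benzyl ethers, the benzyl ester and both doubly benzylic diphenylmethylene ketals), while the naphthalene and the homobenzylic naphthoate C–O bond at the (R) centre are not benzylic and stay.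

## Compound list

1 | 4-bromobenzene-1,2-diol | Oc1ccc(Br)cc1O | starting material
2 | 5-bromo-2,2-diphenyl-1,3-benzodioxole | Brc1ccc2OC(c3ccccc3)(c3ccccc3)Oc2c1 | intermediate
3 | ethyl acetate | CCOC(C)=O | starting material
4 | (2,2-diphenyl-1,3-benzodioxol-5-yl)lithium | [Li]c1ccc2OC(c3ccccc3)(c3ccccc3)Oc2c1 | intermediate
5 | 1,1-bis(2,2-diphenyl-1,3-benzodioxol-5-yl)ethan-1-ol | CC(O)(c1ccc2OC(c3ccccc3)(c3ccccc3)Oc2c1)c1ccc2OC(c3ccccc3)(c3ccccc3)Oc2c1 | intermediate
6 | 1,1-bis(2,2-diphenyl-1,3-benzodioxol-5-yl)ethene | C=C(c1ccc2OC(c3ccccc3)(c3ccccc3)Oc2c1)c1ccc2OC(c3ccccc3)(c3ccccc3)Oc2c1 | intermediate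
7 | sodium (2R)-3-(3,4-dihydroxyphenyl)-2-hydroxypropanoate | [Na+].[O-]C(=O)[C@H](O)Cc1ccc(O)c(O)c1 | starting material
8 | benzyl (2R)-3-[3,4-bis(benzyloxy)phenyl]-2-hydroxypropanoate | O[C@H](Cc1ccc(OCc2ccccc2)c(OCc2ccccc2)c1)C(=O)OCc1ccccc1 | intermediate
9 | propiolic acid | C#CC(=O)O | starting material
10 | benzyl (2R)-3-[3,4-bis(benzyloxy)phenyl]-2-(prop-2-ynoyloxy)propanoate | C#CC(=O)O[C@H](Cc1ccc(OCc2ccccc2)c(OCc2ccccc2)c1)C(=O)OCc1ccccc1 | intermediate
11 | benzyl (2R)-3-[3,4-bis(benzyloxy)phenyl]-2-{[(2E)-3-(morpholin-4-yl)prop-2-enoyl]oxy}propanoate | O=C(/C=C/N1CCOCC1)O[C@H](Cc1ccc(OCc2ccccc2)c(OCc2ccccc2)c1)C(=O)OCc1ccccc1 | intermediate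
12 | benzyl (2R)-3-[3,4-bis(benzyloxy)phenyl]-2-[(3-oxopropanoyl)oxy]propanoate | O=CCC(=O)O[C@H](Cc1ccc(OCc2ccccc2)c(OCc2ccccc2)c1)C(=O)OCc1ccccc1 | intermediate
13 | (2R)-1-(benzyloxy)-3-[3,4-bis(benzyloxy)phenyl]-1-oxopropan-2-yl 5,5-bis(2,2-diphenyl-1,3-benzodioxol-5-yl)-4,5-dihydrofuran-3-carboxylate | O=C(C1=COC(c2ccc3OC(c4ccccc4)(c4ccccc4)Oc3c2)(c2ccc3OC(c4ccccc4)(c4ccccc4)Oc3c2)C1)O[C@H](Cc1ccc(OCc2ccccc2)c(OCc2ccccc2)c1)C(=O)OCc1ccccc1 | intermediate
14 | (2R)-1-(benzyloxy)-3-[3,4-bis(benzyloxy)phenyl]-1-oxopropan-2-yl 8-(2,2-diphenyl-1,3-benzodioxol-5-yl)-2,2-diphenylnaphtho[2,3-d][1,3]dioxole-6-carboxylate | O=C(O[C@H](Cc1ccc(OCc2ccccc2)c(OCc2ccccc2)c1)C(=O)OCc1ccccc1)c1cc(-c2ccc3OC(c4ccccc4)(c4ccccc4)Oc3c2)c2cc3OC(c4ccccc4)(c4ccccc4)Oc3cc2c1 | intermediate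
15 | eritrichin | O=C(O[C@H](Cc1ccc(O)c(O)c1)C(=O)O)c1cc(-c2ccc(O)c(O)c2)c2cc(O)c(O)cc2c1 | target

## Summary

**Total steps:** 6.
**Longest linear sequence:** 4 (steps 1, 2, 5, 6 or steps 3, 4, 5, 6).

**Steps most likely to fail**

**Step 5.**
- What may go wrong: the liberated formylacetate may self-condense or be over-oxidised faster than its radical is intercepted. The dihydrofuran may also open while oxidant is still present.
- Fallback: a two-electron carbenoid assembly without oxidant or free formylacetate, which sets out from 8 and 6 and comes back at 13.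
- Alcohol 8 would be treated with glyoxylic acid chloride tosylhydrazone and PhNMe2, then Et3N, to give benzyl (2R)-3-[3,4-bis(benzyloxy)phenyl]-2-[(2-diazoacetyl)oxy]propanoate F1.
- C-Formylation with the Vilsmeier salt (DMF/(COCl)2, then aq. NaHCO3) would give benzyl (2R)-3-[3,4-bis(benzyloxy)phenyl]-2-[(2-diazo-3-oxopropanoyl)oxy]propanoate F2.
- Slow addition of F2 to 6 and Rh2(OAc)4 in CH2Cl2 would let the alkene CH2 attack the electrophilic carbenoid C2. The formyl oxygen would then close on C4 (formal [3+2]) to give 13, which enters the CSA stage as before.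

**Step 6.**
- What may go wrong: hydrogenolysis of the two hindered diaryl ketals may be slow, the emerging polyphenol may foul the catalyst, and the catechols may air-oxidise on long exposure.
- Fallback: an orthogonal two-stage release, which sets out from 14 and comes back at 15.
- Acid hydrolysis of both ketals (TFA–H2O–CH2Cl2, rt) would give benzyl (2R)-3-[3,4-bis(benzyloxy)phenyl]-2-{[4-(3,4-dihydroxyphenyl)-6,7-dihydroxynaphthalene-2-carbonyl]oxy}propanoate F3.
- The three remaining, unhindered benzyl groups would then fall quickly under H2, Pd/C (1 atm) to give 15.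

**Step 4.**
- What may go wrong: activated propiolic acid may oligomerise under base, and acylation of the hindered, electron-poor secondary alcohol may be sluggish.
- Fallback: the C3 unit is brought in already at the β-heteroatom-acrylate stage; the fallback sets out from 8 and comes back at 11.
- Acylation with commercial (E)-3-ethoxyacryloyl chloride and pyridine in CH2Cl2 would give benzyl (2R)-3-[3,4-bis(benzyloxy)phenyl]-2-{[(2E)-3-ethoxyprop-2-enoyl]oxy}propanoate F4.
- Addition–elimination with morpholine (toluene, 60 °C) would exchange ethoxide for the amine to give 11.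

## Further compounds

F1 | step 5 | benzyl (2R)-3-[3,4-bis(benzyloxy)phenyl]-2-[(2-diazoacetyl)oxy]propanoate | [N-]=[N+]=CC(=O)O[C@H](Cc1ccc(OCc2ccccc2)c(OCc2ccccc2)c1)C(=O)OCc1ccccc1
F2 | step 5 | benzyl (2R)-3-[3,4-bis(benzyloxy)phenyl]-2-[(2-diazo-3-oxopropanoyl)oxy]propanoate | [N-]=[N+]=C(C=O)C(=O)O[C@H](Cc1ccc(OCc2ccccc2)c(OCc2ccccc2)c1)C(=O)OCc1ccccc1
F3 | step 6 | benzyl (2R)-3-[3,4-bis(benzyloxy)phenyl]-2-{[4-(3,4-dihydroxyphenyl)-6,7-dihydroxynaphthalene-2-carbonyl]oxy}propanoate | O=C(O[C@H](Cc1ccc(OCc2ccccc2)c(OCc2ccccc2)c1)C(=O)OCc1ccccc1)c1cc(-c2ccc(O)c(O)c2)c2cc(O)c(O)cc2c1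
F4 | step 4 | benzyl (2R)-3-[3,4-bis(benzyloxy)phenyl]-2-{[(2E)-3-ethoxyprop-2-enoyl]oxy}propanoate | CCO/C=C/C(=O)O[C@H](Cc1ccc(OCc2ccccc2)c(OCc2ccccc2)c1)C(=O)OCc1ccccc1
A1 | direct plan | 4-[3,4-bis(benzyloxy)phenyl]-4-oxobutanoic acid | OC(=O)CCC(=O)c1ccc(OCc2ccccc2)c(OCc2ccccc2)c1
A2 | direct plan | (3E)-3-[3,4-bis(benzyloxy)benzylidene]-5-[3,4-bis(benzyloxy)phenyl]furan-2(3H)-one | O=C1OC(c2ccc(OCc3ccccc3)c(OCc3ccccc3)c2)=C/C1=C\c1ccc(OCc2ccccc2)c(OCc2ccccc2)c1
A3 | direct plan | methyl 6,7-bis(benzyloxy)-4-[3,4-bis(benzyloxy)phenyl]naphthalene-2-carboxylate | COC(=O)c1cc(-c2ccc(OCc3ccccc3)c(OCc3ccccc3)c2)c2cc(OCc3ccccc3)c(OCc3ccccc3)cc2c1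
A4 | direct plan | 6,7-bis(benzyloxy)-4-[3,4-bis(benzyloxy)phenyl]naphthalene-2-carboxylic acid | OC(=O)c1cc(-c2ccc(OCc3ccccc3)c(OCc3ccccc3)c2)c2cc(OCc3ccccc3)c(OCc3ccccc3)cc2c1
A5 | direct plan | benzyl (2R)-3-[3,4-bis(benzyloxy)phenyl]-2-({6,7-bis(benzyloxy)-4-[3,4-bis(benzyloxy)phenyl]naphthalene-2-carbonyl}oxy)propanoate | O=C(O[C@H](Cc1ccc(OCc2ccccc2)c(OCc2ccccc2)c1)C(=O)OCc1ccccc1)c1cc(-c2ccc(OCc3ccccc3)c(OCc3ccccc3)c2)c2cc(OCc3ccccc3)c(OCc3ccccc3)cc2c1
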